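(The readings come from a simulation with constants of no real substance.)

The ratio of incoming ligand to starting complex in Saturday's run and in teal was 1.05 equiv, close to one, so this was no pseudo-first-order case: I treated the two reagents as falling together.

| flask | starting complex | incoming ligand | scavenger | remark | time |
|---|---|---|---|---|---|
| Saturday's | 0.050 M | 1.05 equiv | 0.80 equiv | run made earlier |  |
| Monday's | 0.050 M | 1.05 equiv | 0.40 equiv | run made earlier |  |
| Thursday's | 0.050 M | 1.05 equiv | 1.6 equiv | run made earlier |  |
| teal | 0.050 M | 1.05 equiv | 0.800 equiv | a closed flask charged with all of it at once and left for 2.0 min | 2.0 min |
| blue | 0.050 M | 1.05 equiv | 0.800 equiv | a single well-mixed tank run continuously and read at steady state, 2.0 min in it on average |  |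
| red | 0.050 M | 1.05 equiv (fed, over 2.00 min) | 0.800 equiv | all but incoming ligand at the start; incoming ligand goes in evenly over 2.00 min, the run ends at 2.0 min | 2.0 min |
| amber | 0.050 M (fed, over 2.00 min) | 1.05 equiv | 0.800 equiv | a stirred flask in which starting complex is dosed at a steady rate over 2.00 min without added volume, worked up at 2.0 min | 2.0 min |

Saturday's run (percent of the starting complex charged)

| time / s | complex with one exchanged / % |
|---|---|
| 15.0 | 11.8 |
| 40.0 | 24.0 |
| 80.0 | 37.5 |
| 120 | 43.1 |

Monday's run (percent of the starting complex charged)

| time / min | complex with one exchanged / % |
|---|---|
| 0.200 | 9.8 |
| 0.417 | 18.8 |
| 1.00 | 32.7 |
| 2.50 | 44.4 |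

Thursday's run (percent of the starting complex charged)

| time / min | complex with one exchanged / % |
|---|---|
| 0.200 | 11.3 |
| 0.417 | 19.4 |
| 1.00 | 34.1 |
| 2.50 | 44.2 |

(scatter of a reading: 1 percentage point)

- the stated concentrations are those of everything mixed, before any reaction; amounts are the same in each set-up
- the feed brings no volume worth counting
- the earlier runs were made in a closed, stirred flask

- the set-up with the highest amount of complex with one exchanged at the outlet or at the end, in percent of the starting complex put in ("none" if the first two lie within 2 percentage points) (teal / blue / red / amber / none)
- amount of complex with one exchanged at the outlet or at the end, in percent of the starting complex put in, teal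
- amount of complex with one exchanged at the outlet or at the end, in percent of the starting complex put in, blue
- amount of complex with one exchanged at the outlet or at the end, in percent of the starting complex put in, red
- amount of complex with one exchanged at the outlet or at the end, in percent of the starting complex put in, amber

At the bench I first drew a straight line through the opening slope. Saturday's run carried teal's scavenger, and I took its first reading of complex with one exchanged, with its scatter of 1 percentage point, as the amount converted by then:

τ = 15.0 s / 11.8 % = 2.12 min

I called τ the clock: the time the opening rate would need to consume the whole charge. For one bimolecular step with equal charges, it is also the second-order half-life.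

The straight line makes the converted fraction equal to θ = t/τ, and for teal at 2.0 min this gave:

θ = 0.944

But Saturday's reading of complex with one exchanged, 43.1 % at 120 s, lay far below that, so I took the line to have failed by the time θ approached one. Past that border I used the bimolecular curve:

X = θ / (1 + θ) = 48.6 %

I expected teal's product a little under X. The dose of incoming ligand in red and the dose of starting complex in amber each took 2.00 min, less than τ, so I expected the dosed reagent to pile up. Each dose also ran to the end of its flask, so I placed red and amber below teal.

The forecast gave 42.8 % for teal, 29.5 % for blue, 31 % for red and 29.6 % for amber, with teal best. It warned: “The order in ligand is inferred only from curve shape”.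

The flasks gave 42.1 % for teal, 30.2 % for blue, 30.2 % for red and 29.0 % for amber, so teal was best.

    starting complex + incoming ligand → leaving ligand + complex with one exchanged (k = 0.210 /M/s)
    leaving ligand + incoming ligand ⇌ idle adduct, settled at all times (K = 2500 /M)
    complex with one exchanged + incoming ligand → leaving ligand + complex with two exchanged (k = 0.0740 /M/s)
    scavenger + leaving ligand → scavenged by-product (k = 23.0 /M/s)

In teal the first exchange ran with both reagents present, leaving 52.3 % of the starting complex and 29.6 % of the incoming ligand unbound at 2.00 min, when complex with one exchanged was still made 3.53 times faster than used up, each step taken net. In red the incoming ligand reached 0.0257 M at its highest, and 48.9 % of its charge stood unbound at the end beside 67.5 % of the starting complex. Teal converted 47.7 % against X of 48.6 %.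

For a neighbour of teal charged with 0.12 M of starting complex, with the equivalents and the time held, I reckoned the clock shorter, at 0.883 min, so X became 69.4 %. That flask converted 61.2 % and held 50.7 % of complex with one exchanged.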